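**Plan**
- Retrosynthesis: the two phenol MOM ethers come off last; ring C (the dihydropyranone) is then cut at C2–C3 and at O1–C8a in one stroke, giving 2,2-dimethyl-2H-chromene-6-carbaldehyde and the silyl enol ether of an acetophenone whose future C8a carries fluorine.
- Enabling feature: in ring A, C8a is ortho to C4a (which bears the C4 carbonyl) and meta to both oxygens at C5 and C7. A C8a–F bond is therefore open to addition–elimination by the C2 oxygen, and the unit C3=C4(OSiMe3)–C4a=C8a(F) acts as a benzo-fused Danishefsky-type diene that ends the annulation by loss of Me3SiF.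
- Ring A comes from 5-fluororesorcinol by three directed ortho-metalations: prenyl between the two OMOM groups, then prenyl and acetyl at the two positions between F and OMOM, which are equivalent after the first prenylation.
- Forward order: ring A substituents (steps 1–5), the pyran ring of the chromene by propargyl ether Claisen cyclisation (steps 6–7), ring C last by the annulation (step 8), deprotection (step 9).
- Stereochemistry: C2, the only stereocentre, is set in step 8 by a chiral oxazaborolidinone-catalysed Mukaiyama aldol on the Si face of the aldehyde; the C–O closure occurs at the aryl carbon and leaves C2 untouched.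

Key step: step 8

Assumption: the N-tosyl-D-tryptophan-derived oxazaborolidinone is taken to be the antipode that leaves the Si face of a coordinated aryl aldehyde open; should the sense prove opposite, the L-tryptophan-derived catalyst is used instead.

**Route**

Step 1
Reactants: 1 5-fluorobenzene-1,3-diol
Product: 2 1-fluoro-3,5-bis(methoxymethoxy)benzene
Conditions: NaH, DMF, 0 °C; MOMCl, 0 °C → rt
Reagents that add atoms: chloromethyl methyl ether, COCCl
Why: Double O-alkylation of the bis-phenoxide (Williamson-type acetal formation) installs two groups that direct ortho-metalation and stay inert, meta to fluorine, in the later SNAr.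

Step 2
Reactants: 2 1-fluoro-3,5-bis(methoxymethoxy)benzene
Product: 4 5-fluoro-1,3-bis(methoxymethoxy)-2-(3-methylbut-2-en-1-yl)benzene, via aryllithium 3 (not isolated)
Conditions: n-BuLi, THF, −20 °C; CuI (10 mol%), prenyl bromide, −20 °C → rt
Reagents that add atoms: 1-bromo-3-methylbut-2-ene (prenyl bromide), CC(C)=CCBr
Why: Directed ortho-metalation should occur at the position flanked by two coordinating OMOM groups, giving an aryllithium para to fluorine that cannot lose LiF, and copper-assisted allylation at the primary carbon of prenyl bromide gives the linear prenyl arene.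

Step 3
Reactants: 4 5-fluoro-1,3-bis(methoxymethoxy)-2-(3-methylbut-2-en-1-yl)benzene
Product: 6 1-fluoro-3,5-bis(methoxymethoxy)-2,4-bis(3-methylbut-2-en-1-yl)benzene, via aryllithium 5 (not isolated)
Conditions: s-BuLi, TMEDA, THF, −78 °C; CuI (10 mol%), prenyl bromide, −78 °C, then → 0 °C
Reagents that add atoms: 1-bromo-3-methylbut-2-ene (prenyl bromide), CC(C)=CCBr
Why: The two remaining ring positions are equivalent and each is acidified by an ortho fluorine and an ortho OMOM group, so directed ortho-metalation at −78 °C (below the temperature of LiF loss) followed by allylation should give a single diprenyl arene.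

Step 4
Reactants: 6 1-fluoro-3,5-bis(methoxymethoxy)-2,4-bis(3-methylbut-2-en-1-yl)benzene
Product: 8 1-[2-fluoro-4,6-bis(methoxymethoxy)-3,5-bis(3-methylbut-2-en-1-yl)phenyl]ethan-1-one, via aryllithium 7 (not isolated)
Conditions: s-BuLi, TMEDA, THF, −78 °C; MeC(O)N(OMe)Me, −78 °C; AcOH, −78 °C
Reagents that add atoms: N-methoxy-N-methylacetamide, CC(=O)N(C)OC
Why: Directed ortho-metalation at the last ring C–H (between F and OMOM) and acyl transfer from the N-methoxy-N-methylamide, which does not over-add, should give the methyl ketone (Weinreb ketone synthesis).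

Step 5
Reactants: 8 1-[2-fluoro-4,6-bis(methoxymethoxy)-3,5-bis(3-methylbut-2-en-1-yl)phenyl]ethan-1-one
Product: 10 ({1-[2-fluoro-4,6-bis(methoxymethoxy)-3,5-bis(3-methylbut-2-en-1-yl)phenyl]ethenyl}oxy)trimethylsilane, via lithium enolate 9 (not isolated)
Conditions: LiN(i-Pr)2, THF, −78 °C; Me3SiCl, −78 → 0 °C; pentane, filtration
Reagents that add atoms: chlorotrimethylsilane, C[Si](C)(C)Cl
Why: Kinetic deprotonation of the methyl ketone (the only enolisable site) and O-silylation of the enolate give the enol silane, which is used directly.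

Step 6
Reactants: 11 4-hydroxybenzaldehyde
Product: 12 4-[(2-methylbut-3-yn-2-yl)oxy]benzaldehyde
Conditions: 3-chloro-3-methylbut-1-yne, K2CO3, KI, CuI (cat.), acetone, reflux
Reagents that add atoms: 3-chloro-3-methylbut-1-yne, C#CC(C)(C)Cl
Why: Copper-assisted O-alkylation of the phenoxide by the tertiary propargylic chloride is the standard entry to 1,1-dimethylpropargyl aryl ethers.

Step 7
Reactants: 12 4-[(2-methylbut-3-yn-2-yl)oxy]benzaldehyde
Product: 13 2,2-dimethyl-2H-chromene-6-carbaldehyde
Conditions: PhNEt2, 190 °C
Reagents that add atoms: none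
Why: Aryl propargyl ether Claisen rearrangement, 1,5-hydrogen shift and oxa-6π electrocyclisation should give the 2,2-dimethylchromene, the two ortho positions being equivalent.

Step 8
Reactants: 10 ({1-[2-fluoro-4,6-bis(methoxymethoxy)-3,5-bis(3-methylbut-2-en-1-yl)phenyl]ethenyl}oxy)trimethylsilane; 13 2,2-dimethyl-2H-chromene-6-carbaldehyde
Product: 15 (2S)-2-(2,2-dimethyl-2H-chromen-6-yl)-5,7-bis(methoxymethoxy)-6,8-bis(3-methylbut-2-en-1-yl)-2,3-dihydro-4H-chromen-4-one, via silyl aldol 14 (not isolated)
Conditions: B-butyl oxazaborolidinone from N-tosyl-D-tryptophan and BuB(OH)2 (20 mol%), EtCN, −78 °C; then Bu4N[Ph3SiF2] (0.3 equiv), THF, −78 → 0 °C; pH 7 buffer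
Reagents that add atoms: none
Why: The boron Lewis acid binds the formyl group of 13 and enol silane 10 adds through an open transition state (Mukaiyama aldol) to give silyl ether 14; fluoride then frees the C2 alkoxide, which adds to C8a and expels fluoride through a Meisenheimer intermediate stabilised by the C4 carbonyl, and the expelled fluoride desilylates the next molecule of 14, so that the net change is a formal [4+2] annulation with loss of Me3SiF. The closest known reaction types are the oxazaborolidinone-catalysed Mukaiyama aldol of aryl methyl ketone enol silanes with aryl aldehydes, the fluoride-relayed SNAr of silyl ethers with ortho-acyl aryl fluorides, and the aldehyde annulation of Danishefsky-type dienes, whose methoxy leaving group is here replaced by the C8a fluorine. Ring C is the only ring closed, by a 6-endo-trig addition–elimination at C8a in which the C4a=C8a bond lies inside the new ring. C2 is set in the aldol stage by the catalyst, which shields the Re face of the coordinated aldehyde so that attack on the Si face gives the S centre, and C2 is not touched by the closure at the aryl carbon. The step needs the alkoxide to close on C8a faster than it fragments by retro-aldol or eliminates to the enone, and this is secured by the ortho carbonyl activation, the meta placing of both OMOM groups, the six-membered transition state, the low stationary alkoxide concentration under fluoride relay and the strength of the Si–F bond formed. Regiochemistry needs no control because C8a is the only ring carbon that carries a leaving group.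

Step 9
Reactants: 15 (2S)-2-(2,2-dimethyl-2H-chromen-6-yl)-5,7-bis(methoxymethoxy)-6,8-bis(3-methylbut-2-en-1-yl)-2,3-dihydro-4H-chromen-4-one
Product: 16 (2S)-2-(2,2-dimethyl-2H-chromen-6-yl)-5,7-dihydroxy-6,8-bis(3-methylbut-2-en-1-yl)-2,3-dihydro-4H-chromen-4-one
Conditions: 3 M aq HCl, MeOH, THF, 40 °C
Reagents that add atoms: none
Why: Acid-catalysed acetal exchange with methanol should remove both MOM groups (the C5 ether first, helped by the C4 carbonyl) under conditions mild enough to spare the prenyl groups, the chromene and the C2 centre, as is usual for prenylated flavanones.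

**Compound list**
1 | 5-fluorobenzene-1,3-diol | Oc1cc(O)cc(F)c1 | starting material
2 | 1-fluoro-3,5-bis(methoxymethoxy)benzene | COCOc1cc(OCOC)cc(F)c1 | intermediate
3 | [4-fluoro-2,6-bis(methoxymethoxy)phenyl]lithium | [Li]c1c(OCOC)cc(F)cc1OCOC | intermediate
4 | 5-fluoro-1,3-bis(methoxymethoxy)-2-(3-methylbut-2-en-1-yl)benzene | COCOc1cc(F)cc(OCOC)c1CC=C(C)C | intermediate
5 | [6-fluoro-2,4-bis(methoxymethoxy)-3-(3-methylbut-2-en-1-yl)phenyl]lithium | [Li]c1c(F)cc(OCOC)c(CC=C(C)C)c1OCOC | intermediate
6 | 1-fluoro-3,5-bis(methoxymethoxy)-2,4-bis(3-methylbut-2-en-1-yl)benzene | COCOc1cc(F)c(CC=C(C)C)c(OCOC)c1CC=C(C)C | intermediate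
7 | [2-fluoro-4,6-bis(methoxymethoxy)-3,5-bis(3-methylbut-2-en-1-yl)phenyl]lithium | [Li]c1c(F)c(CC=C(C)C)c(OCOC)c(CC=C(C)C)c1OCOC | intermediate
8 | 1-[2-fluoro-4,6-bis(methoxymethoxy)-3,5-bis(3-methylbut-2-en-1-yl)phenyl]ethan-1-one | CC(=O)c1c(F)c(CC=C(C)C)c(OCOC)c(CC=C(C)C)c1OCOC | intermediate
9 | lithium 1-[2-fluoro-4,6-bis(methoxymethoxy)-3,5-bis(3-methylbut-2-en-1-yl)phenyl]ethen-1-olate | [Li]OC(=C)c1c(F)c(CC=C(C)C)c(OCOC)c(CC=C(C)C)c1OCOC | intermediate
10 | ({1-[2-fluoro-4,6-bis(methoxymethoxy)-3,5-bis(3-methylbut-2-en-1-yl)phenyl]ethenyl}oxy)trimethylsilane | C=C(O[Si](C)(C)C)c1c(F)c(CC=C(C)C)c(OCOC)c(CC=C(C)C)c1OCOC | intermediate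
11 | 4-hydroxybenzaldehyde | O=Cc1ccc(O)cc1 | starting material
12 | 4-[(2-methylbut-3-yn-2-yl)oxy]benzaldehyde | C#CC(C)(C)Oc1ccc(C=O)cc1 | intermediate
13 | 2,2-dimethyl-2H-chromene-6-carbaldehyde | CC1(C)C=Cc2cc(C=O)ccc2O1 | intermediate
14 | (3S)-3-(2,2-dimethyl-2H-chromen-6-yl)-1-[2-fluoro-4,6-bis(methoxymethoxy)-3,5-bis(3-methylbut-2-en-1-yl)phenyl]-3-[(trimethylsilyl)oxy]propan-1-one | CC(C)=CCc1c(OCOC)c(CC=C(C)C)c(F)c(c1OCOC)C(=O)C[C@@H](c1ccc2c(c1)C=CC(C)(C)O2)O[Si](C)(C)C | intermediate
15 | (2S)-2-(2,2-dimethyl-2H-chromen-6-yl)-5,7-bis(methoxymethoxy)-6,8-bis(3-methylbut-2-en-1-yl)-2,3-dihydro-4H-chromen-4-one | CC(C)=CCc1c(OCOC)c(CC=C(C)C)c2c(c1OCOC)C(=O)C[C@@H](c1ccc3c(c1)C=CC(C)(C)O3)O2 | intermediate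
16 | (2S)-2-(2,2-dimethyl-2H-chromen-6-yl)-5,7-dihydroxy-6,8-bis(3-methylbut-2-en-1-yl)-2,3-dihydro-4H-chromen-4-one | CC(C)=CCc1c(O)c(CC=C(C)C)c2c(c1O)C(=O)C[C@@H](c1ccc3c(c1)C=CC(C)(C)O3)O2 | target

**Step count**
Total: 9 steps. Longest linear sequence: 7 steps (steps 1, 2, 3, 4, 5, 8, 9).

**Steps most likely to fail**

Step 8. Once the silyl group is removed, the β-alkoxide may fragment by retro-aldol and re-add without catalyst control, which would lower the enantiomeric purity. It may also eliminate to the enone before it closes on the electron-rich fluoroarene, and the product may open at O1–C2 in the basic fluoride medium. The fallback sets out from ketone 8 and returns at 15; it sets C2 on a preformed ring C, so no aldolate is involved. Claisen condensation of 8 with ethyl formate (NaH, THF) should give sodium 3-[2-fluoro-4,6-bis(methoxymethoxy)-3,5-bis(3-methylbut-2-en-1-yl)phenyl]-3-oxoprop-1-en-1-olate F1. On warming in DMF its enolate oxygen should displace the C8a fluorine to give 5,7-bis(methoxymethoxy)-6,8-bis(3-methylbut-2-en-1-yl)-4H-chromen-4-one F2. Commercial 6-bromo-2,2-dimethyl-2H-chromene is converted by n-BuLi (THF, −78 °C) into (2,2-dimethyl-2H-chromen-6-yl)lithium F3 and, with B(OMe)3 and aqueous HCl work-up, into (2,2-dimethyl-2H-chromen-6-yl)boronic acid F4. Enantioselective conjugate addition of F4 to F2 with Pd(OCOCF3)2 and a tert-butyl pyridine-oxazoline ligand (antipode chosen for the 2S product; NH4PF6, H2O, 1,2-dichloroethane, 60 °C) should then give 15.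

Step 3. Metalation may take place at the benzylic–allylic CH2 of the first prenyl group instead of the ring. The ortho-fluoroaryllithium may lose LiF to an aryne before the C–C bond has formed, and prenyl bromide may be attacked at its tertiary end. The fallback sets out from 2 and returns at 6; it makes the C–C bond next to fluorine by palladium catalysis before any alkene is present and leaves for lithiation only a position para to fluorine. NBS in MeCN should brominate 2 between F and OMOM (para to the second OMOM) to give 2-bromo-1-fluoro-3,5-bis(methoxymethoxy)benzene F5. Linear-selective Negishi coupling of F5 with prenylzinc bromide F6 (from prenyl bromide, Zn and LiCl in THF) under Pd(OAc)2 and the biaryl phosphine CPhos should give 1-fluoro-3,5-bis(methoxymethoxy)-2-(3-methylbut-2-en-1-yl)benzene F7. Lithiation with n-BuLi between the two OMOM groups gives [4-fluoro-2,6-bis(methoxymethoxy)-3-(3-methylbut-2-en-1-yl)phenyl]lithium F8, which is prenylated as in step 2 to give 6.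

Step 4. Addition of the doubly ortho-substituted aryllithium to the amide may be slow at −78 °C, so that proton transfer from the acetyl group of the amide, or LiF loss on warming, takes over. The fallback sets out from 6 (through aryllithium 7) and returns at 8; it uses a faster carbonyl addition at the alcohol oxidation level. Aryllithium 7 is trapped at −78 °C with acetaldehyde and quenched with AcOH to give racemic 1-[2-fluoro-4,6-bis(methoxymethoxy)-3,5-bis(3-methylbut-2-en-1-yl)phenyl]ethan-1-ol F9. Oxidation with Dess–Martin periodinane (NaHCO3, CH2Cl2) should give 8.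

**Further compounds**
F1 | step 8 | sodium 3-[2-fluoro-4,6-bis(methoxymethoxy)-3,5-bis(3-methylbut-2-en-1-yl)phenyl]-3-oxoprop-1-en-1-olate | [Na+].[O-]C=CC(=O)c1c(F)c(CC=C(C)C)c(OCOC)c(CC=C(C)C)c1OCOC
F2 | step 8 | 5,7-bis(methoxymethoxy)-6,8-bis(3-methylbut-2-en-1-yl)-4H-chromen-4-one | CC(C)=CCc1c(OCOC)c(CC=C(C)C)c2occc(=O)c2c1OCOC
F3 | step 8 | (2,2-dimethyl-2H-chromen-6-yl)lithium | [Li]c1ccc2OC(C)(C)C=Cc2c1
F4 | step 8 | (2,2-dimethyl-2H-chromen-6-yl)boronic acid | OB(O)c1ccc2OC(C)(C)C=Cc2c1
F5 | step 3 | 2-bromo-1-fluoro-3,5-bis(methoxymethoxy)benzene | COCOc1cc(OCOC)c(Br)c(F)c1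
F6 | step 3 | prenylzinc bromide | CC(C)=CC[Zn]Br
F7 | step 3 | 1-fluoro-3,5-bis(methoxymethoxy)-2-(3-methylbut-2-en-1-yl)benzene | COCOc1cc(OCOC)c(CC=C(C)C)c(F)c1
F8 | step 3 | [4-fluoro-2,6-bis(methoxymethoxy)-3-(3-methylbut-2-en-1-yl)phenyl]lithium | [Li]c1c(OCOC)cc(F)c(CC=C(C)C)c1OCOC
F9 | step 4 | 1-[2-fluoro-4,6-bis(methoxymethoxy)-3,5-bis(3-methylbut-2-en-1-yl)phenyl]ethan-1-ol (racemic) | CC(O)c1c(F)c(CC=C(C)C)c(OCOC)c(CC=C(C)C)c1OCOC
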